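**Assumptions:** The target is (S)-17-methylnonadecyl 2,3-dihydroxybenzoate. I read 16 CH₂ groups between the stereocentre and the ester oxygen, and the stereocentre is S. I assume (S)-3-methylpentanoic acid and 16-hydroxyhexadecanoic acid (juniperic acid) are purchasable.

## Retrosynthetic overview
1. Disconnect the catechol ester at the acyl C–O bond. This gives 2,3-dihydroxybenzoic acid and (S)-17-methylnonadecan-1-ol.
2. Disconnect the alcohol at the C16–C17 bond (the CH₂–CH₂ bond next to the CH(CH₃) carbon) by anodic decarboxylative radical–radical (Kolbe) coupling. The partners are the cheap chiral acid (S)-3-methylpentanoic acid, which supplies the only stereocentre, and 16-hydroxyhexadecanoic acid, which supplies the C15 hydroxy chain.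
3. No rings are formed, because the arene is purchased. The stereocentre is β to the radical carbon, so it is never touched.

## Route

**Step 1**
Reactants: **1** (S)-3-methylpentanoic acid (4 equiv); **2** 16-hydroxyhexadecanoic acid (1 equiv)
Product: **3** (S)-17-methylnonadecan-1-ol
Conditions: Me₄N·OH (0.3 equiv relative to total acid), acetone/MeOH 9:1, graphite(+)/graphite(–), rapid alternating polarity electrolysis (50 ms), undivided cell, rt
Reagents that add atoms: none (CO₂ is lost; Me₄N·OH only forms the carboxylate salts)
Why: Kolbe electrolysis. Anodic oxidation of the carboxylates gives acyloxy radicals, which lose CO₂ to give •CH₂CH(CH₃)Et and •(CH₂)₁₅OH. These couple to form the C16–C17 bond. The stereocentre is β to the radical carbon and no bond to it changes, so the S configuration is retained. Excess of the cheap short acid favours the cross product. The side products are volatile 3,6-dimethyloctane and a polar C30 diol, both easily separated from the alcohol.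
**Proposed new method:** Rapid-alternating-polarity Kolbe cross-coupling has not, to my knowledge, been shown for an unprotected long-chain ω-hydroxy acid with a β-stereogenic short acid. Mechanistically, alternating polarity keeps the electrode surface clean. The amphiphilic hydroxy-carboxylate adsorbs on graphite and raises the local primary-radical concentration. The free primary OH should survive because carboxylate oxidation is faster than alcohol oxidation at these potentials. The closest known reaction is Kolbe heterocoupling under alternating-polarity conditions.

**Step 2**
Reactants: **3** (S)-17-methylnonadecan-1-ol (1 equiv); **4** 2,3-dihydroxybenzoic acid (1.5 equiv)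
Product: **5** Gentiside G, (S)-17-methylnonadecyl 2,3-dihydroxybenzoate
Conditions: p-TsOH·H₂O (10 mol%), toluene, reflux (110 °C), Dean–Stark trap, N₂, 16–24 h; wash with NaHCO₃(aq) to remove excess **4**
Reagents that add atoms: none (the acid catalyst is not incorporated)
Why: Fischer esterification. The primary alcohol attacks the protonated carboxylic acid, and water is removed azeotropically. The 2-OH and 3-OH phenols are weak nucleophiles (the 2-OH is hydrogen-bonded to the carbonyl), so only the acid is esterified. The remote sp³ stereocentre cannot epimerise under these conditions, and 110 °C is well below the temperature at which 2,3-dihydroxybenzoic acid decarboxylates.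

## Checks
- **Carbon count:** Step 1 joins HO(CH₂)₁₅• with •CH₂CH(CH₃)CH₂CH₃ to give HO(CH₂)₁₆CH(CH₃)CH₂CH₃, which is 17-methylnonadecan-1-ol. Esterifying it with **4** gives exactly the target SMILES.
- **Stereochemistry:** In **1**, **3** and **5** the centre has the same neighbour order and the same CIP ranking (chain > ethyl > methyl > H), so S is retained.
- **Functional group tolerance:** The free OH in Step 1 and the catechol in Step 2 are tolerated under the stated conditions, and the catechol is only introduced after the electrolysis.

## Compound list
1 | (S)-3-methylpentanoic acid | CC[C@H](C)CC(=O)O | starting material
2 | 16-hydroxyhexadecanoic acid | OCCCCCCCCCCCCCCCC(=O)O | starting material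
3 | (S)-17-methylnonadecan-1-ol | CC[C@H](C)CCCCCCCCCCCCCCCCO | intermediate
4 | 2,3-dihydroxybenzoic acid | OC(=O)c1cccc(O)c1O | starting material
5 | Gentiside G | CC[C@H](C)CCCCCCCCCCCCCCCCOC(=O)c1cccc(O)c1O | target

**Total steps:** 2. **Longest linear sequence:** 2.

## Three most likely failure points
The route has only two steps, so the third entry is a sub-problem inside Step 1.

1. **Step 1, the new alternating-polarity Kolbe cross-coupling** may give low yield from anodic oxidation of the free OH or from Hofer–Moest ether formation.
   Fallback (known chemistry): Kochi–Schlosser Li₂CuCl₄-catalysed coupling of (S)-2-methylbutylmagnesium bromide (from (S)-1-bromo-2-methylbutane) with 15-bromopentadecan-1-ol (as its alkoxide or THP ether, using excess Grignard), followed by deprotection if needed.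
2. **Step 2, direct esterification** may suffer from catechol oxidation, depside formation or incomplete conversion.
   Fallback: dibenzylate 2,3-dihydroxybenzoic acid and hydrolyse the resulting benzyl ester to give 2,3-bis(benzyloxy)benzoic acid. Couple it with **3** using DCC/DMAP, then remove the benzyl groups with H₂, Pd/C.
3. **Step 1, cross- versus homo-coupling selectivity and isolation** could make the C30 diol or dimethyloctane contaminate **3**, or give a poor cross yield.
   Fallback: Ni-catalysed decarboxylative cross-electrophile coupling of the N-hydroxyphthalimide ester of **1** with 15-bromopentadecan-1-ol (a known redox-active-ester/alkyl-bromide coupling).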